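**Plan**

- Cuts: first the C10–C11 bond of the aldol unit C9(=O)–C10H(CH3)–C11H(OH), which lies inside the 14-membered lactone with C11 two carbons from the ring-oxygen-bearing C13. The open form is therefore an α-bromo ethyl ketone tied through the C1–O–C13 ester to a C11 aldehyde. Then the ester C1–O13, then C9–C10 (ketone synthesis) and C4–C5 (aldol) of the C1–C10 acid.
- Forward: C5–C9 piece from meso-2,4-dimethylglutaric anhydride, extension to C1 with a β-ketoimide, esterification with the C11–C13 alcohol, and last the only ring (14-membered) by an SmI2-mediated intramolecular Reformatsky-type aldol.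
- Helpers: Br at C10 (activating group, consumed in the ring closure) and a 3,5-acetonide (temporary 1,3-dioxane that keeps O5 off the C9 ketone and stiffens C2–C6; removed last).
- Stereochemistry: C6/C8 from lipase desymmetrisation of a meso diol; C2 from an Evans auxiliary; C4/C5 from the titanium ketoimide aldol; C3 from chelate-controlled reduction; C12/C13 from (Z)-crotylboration; C10/C11 in the ring closure ((Z)-enolate, chair transition state, anti-Felkin addition to the C12-branched aldehyde).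

Key step: step 18

Remark (assumption): Pseudomonas fluorescens lipase (Amano AK) with vinyl acetate is taken to acetylate meso diol 15 on the arm that gives monoacetate 16; the rest of the route depends only on that sense. Atom numbers C1–C13 are those of the macrolide.

**Route**

Step 1
Reactants: 1 cis-but-2-ene; 2 acetaldehyde
Product: 7 (2R,3R)-3-methylpent-4-en-2-ol, via (Z)-but-2-enylpotassium 3 (not isolated), via potassium crotylborate 4 (not isolated), via (Z)-crotyldiisopinocampheylborane 5 (not isolated), via borinate ester 6 (not isolated)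
Conditions: KOtBu, n-BuLi, THF, −78 → −45 °C; (−)-Ipc2BOMe [from (+)-α-pinene], −78 °C; BF3·OEt2; 2, −78 °C; then NaOH, H2O2
Reagents that add atoms: none
Why: Brown asymmetric (Z)-crotylboration passes through a chair Zimmerman–Traxler transition state, so the Z geometry fixes the syn C12/C13 relationship and the isopinocampheyl groups from (+)-α-pinene select the aldehyde face that gives the 2R,3R alcohol.

Step 2
Reactants: 8 (4R)-4-benzyl-3-propanoyl-1,3-oxazolidin-2-one; 9 propanal
Product: 12 (4R)-4-benzyl-3-[(2R,3S)-3-hydroxy-2-methylpentanoyl]-1,3-oxazolidin-2-one, via boron enolate 10 (not isolated), via boron aldolate 11 (not isolated)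
Conditions: Bu2BOTf, iPr2NEt, CH2Cl2, 0 °C; 9, −78 → 0 °C; then pH 7 buffer, MeOH, H2O2
Reagents that add atoms: none
Why: Evans syn-aldol reaction, in which the (Z)-boron enolate adds through a chair Zimmerman–Traxler transition state on the face away from the benzyl group and so sets C2 as R (the carbinol centre is oxidised away in step 3).

Step 3
Reactants: 12 (4R)-4-benzyl-3-[(2R,3S)-3-hydroxy-2-methylpentanoyl]-1,3-oxazolidin-2-one
Product: 13 (4R)-4-benzyl-3-[(2R)-2-methyl-3-oxopentanoyl]-1,3-oxazolidin-2-one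
Conditions: SO3·pyridine, DMSO, iPr2NEt, CH2Cl2, −10 °C
Reagents that add atoms: none
Why: Parikh–Doering oxidation gives the β-ketoimide, and C2 keeps its configuration because allylic 1,3-strain holds the C2–H bond in the imide plane and suppresses enolisation toward C2.

Step 4
Reactants: 14 meso-2,4-dimethylglutaric anhydride
Product: 15 meso-2,4-dimethylpentane-1,5-diol
Conditions: LiAlH4, THF, 0 °C → reflux
Reagents that add atoms: none
Why: Hydride reduction of the cyclic anhydride takes both carbonyls to CH2OH without touching the methyl-bearing centres, so the meso relationship of the future C6 and C8 methyls is kept.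

Step 5
Reactants: 15 meso-2,4-dimethylpentane-1,5-diol
Product: 16 (2S,4R)-5-hydroxy-2,4-dimethylpentyl acetate
Conditions: Amano lipase AK, vinyl acetate, THF, rt
Reagents that add atoms: vinyl acetate (C=COC(C)=O)
Why: Lipase-catalysed transesterification distinguishes the two enantiotopic hydroxymethyl arms of the meso diol (enzymatic desymmetrisation) and thereby fixes the absolute configuration of C6 and C8 in one step.

Step 6
Reactants: 16 (2S,4R)-5-hydroxy-2,4-dimethylpentyl acetate
Product: 18 (2R,4S)-5-acetoxy-2,4-dimethylpentanoic acid, via acetoxy aldehyde 17 (not isolated)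
Conditions: TEMPO (cat.), PhI(OAc)2, MeCN–H2O, rt
Reagents that add atoms: water (O)
Why: Nitroxyl-catalysed oxidation carries the primary alcohol through the aldehyde hydrate to the acid under near-neutral conditions that leave the acetate and the α-stereocentre (C8) alone.

Step 7
Reactants: 18 (2R,4S)-5-acetoxy-2,4-dimethylpentanoic acid
Product: 20 (2S,4R)-5-[methoxy(methyl)amino]-2,4-dimethyl-5-oxopentyl acetate, via acyl imidazole 19 (not isolated)
Conditions: CDI, CH2Cl2, rt; then MeNHOMe·HCl, rt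
Reagents that add atoms: N,O-dimethylhydroxylamine hydrochloride (CNOC.Cl)
Why: Amide coupling through the acyl imidazolide gives the Weinreb amide, a C9 carbonyl mask that tolerates the Lewis acid, hydride, peroxide and acylation steps ahead and later gives a ketone with a Grignard reagent.

Step 8
Reactants: 20 (2S,4R)-5-[methoxy(methyl)amino]-2,4-dimethyl-5-oxopentyl acetate
Product: 21 (2R,4S)-5-hydroxy-N-methoxy-N,2,4-trimethylpentanamide
Conditions: K2CO3, MeOH, 0 °C; used at once
Reagents that add atoms: none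
Why: Base-catalysed transesterification (methanolysis) removes the acetate while the Weinreb amide is inert to K2CO3 in cold MeOH, and immediate use forestalls lactonisation.

Step 9
Reactants: 21 (2R,4S)-5-hydroxy-N-methoxy-N,2,4-trimethylpentanamide
Product: 22 (2R,4S)-N-methoxy-N,2,4-trimethyl-5-oxopentanamide
Conditions: Dess–Martin periodinane, NaHCO3, CH2Cl2, 0 °C → rt
Reagents that add atoms: none
Why: Dess–Martin oxidation under buffered conditions gives the α-branched aldehyde (C5) without epimerisation at C6.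

Step 10
Reactants: 13 (4R)-4-benzyl-3-[(2R)-2-methyl-3-oxopentanoyl]-1,3-oxazolidin-2-one; 22 (2R,4S)-N-methoxy-N,2,4-trimethyl-5-oxopentanamide
Product: 24 (4R)-4-benzyl-3-[(2R,4R,5S,6S,8R)-5-hydroxy-9-[methoxy(methyl)amino]-2,4,6,8-tetramethyl-3,9-dioxononanoyl]-1,3-oxazolidin-2-one, via titanium enolate 23 (not isolated)
Conditions: 13, TiCl4, iPr2NEt, CH2Cl2, −10 °C; then 22, −78 → −40 °C; aq. NH4Cl
Reagents that add atoms: none
Why: Evans titanium-enolate aldol of a β-ketoimide, in which the (Z)-enolate adds through a chelated chair transition state whose face is fixed by the C2 stereocentre to give the 2,4-syn-4,5-syn adduct, which is also the anti-Felkin (matched) sense for the C6-branched aldehyde, so C4 and C5 are set together.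

Step 11
Reactants: 24 (4R)-4-benzyl-3-[(2R,4R,5S,6S,8R)-5-hydroxy-9-[methoxy(methyl)amino]-2,4,6,8-tetramethyl-3,9-dioxononanoyl]-1,3-oxazolidin-2-one
Product: 25 (4R)-4-benzyl-3-[(2R,3S,4R,5S,6S,8R)-3,5-dihydroxy-9-[methoxy(methyl)amino]-2,4,6,8-tetramethyl-9-oxononanoyl]-1,3-oxazolidin-2-one
Conditions: Zn(BH4)2, CH2Cl2–Et2O, −78 → −20 °C
Reagents that add atoms: none
Why: Chelation-controlled reduction, in which zinc ties the C3 ketone to the C5 hydroxyl and hydride attacks the open face of the chelate to give the 3,5-syn diol (C3 S), while imide and Weinreb amide are not reduced at low temperature.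

Step 12
Reactants: 25 (4R)-4-benzyl-3-[(2R,3S,4R,5S,6S,8R)-3,5-dihydroxy-9-[methoxy(methyl)amino]-2,4,6,8-tetramethyl-9-oxononanoyl]-1,3-oxazolidin-2-one
Product: 26 (4R)-4-benzyl-3-[(2R,3S,4R,5S,6S,8R)-3,5-(isopropylidenedioxy)-9-[methoxy(methyl)amino]-2,4,6,8-tetramethyl-9-oxononanoyl]-1,3-oxazolidin-2-one
Conditions: 2,2-dimethoxypropane, CSA (cat.), CH2Cl2, rt
Reagents that add atoms: 2,2-dimethoxypropane (COC(C)(C)OC)
Why: Acid-catalysed transketalisation locks the syn-1,3-diol as its acetonide, the temporary ring that keeps O5 away from the later C9 ketone and O3/O5 out of the acylation steps.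

Step 13
Reactants: 26 (4R)-4-benzyl-3-[(2R,3S,4R,5S,6S,8R)-3,5-(isopropylidenedioxy)-9-[methoxy(methyl)amino]-2,4,6,8-tetramethyl-9-oxononanoyl]-1,3-oxazolidin-2-one
Product: 28 (2R,3S,4R,5S,6S,8R)-3,5-(isopropylidenedioxy)-9-[methoxy(methyl)amino]-2,4,6,8-tetramethyl-9-oxononanoic acid, via peroxy acid 27 (not isolated)
Conditions: LiOH, H2O2, THF–H2O, 0 °C; then aq. Na2SO3
Reagents that add atoms: hydrogen peroxide (OO)
Why: Hydroperoxide cleavage of the Evans imide attacks the exocyclic carbonyl selectively and frees the C1 acid without epimerising C2, while Weinreb amide and acetonide are untouched.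

Step 14
Reactants: 28 (2R,3S,4R,5S,6S,8R)-3,5-(isopropylidenedioxy)-9-[methoxy(methyl)amino]-2,4,6,8-tetramethyl-9-oxononanoic acid
Product: 29 (2R,3S,4R,5S,6S,8R)-3,5-(isopropylidenedioxy)-2,4,6,8-tetramethyl-9-oxoundecanoic acid
Conditions: EtMgBr (3.5 equiv), THF, −10 → 0 °C; aq. HCl to pH 3
Reagents that add atoms: ethylmagnesium bromide (CC[Mg]Br)
Why: Weinreb ketone synthesis, in which the first equivalent of Grignard reagent forms the inert magnesium carboxylate and further reagent adds once to the amide to give a chelated tetrahedral intermediate that collapses to the ethyl ketone only on work-up, installing C10 and its methyl.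

Step 15
Reactants: 29 (2R,3S,4R,5S,6S,8R)-3,5-(isopropylidenedioxy)-2,4,6,8-tetramethyl-9-oxoundecanoic acid; 7 (2R,3R)-3-methylpent-4-en-2-ol
Product: 31 (2R,3R)-3-methylpent-4-en-2-yl (2R,3S,4R,5S,6S,8R)-3,5-(isopropylidenedioxy)-2,4,6,8-tetramethyl-9-oxoundecanoate, via mixed anhydride 30 (not isolated)
Conditions: 2,4,6-trichlorobenzoyl chloride, Et3N, toluene, rt; then 7, DMAP, rt
Reagents that add atoms: none
Why: Yamaguchi esterification, in which the mixed trichlorobenzoic anhydride is attacked at the aliphatic carbonyl by the secondary alcohol under DMAP catalysis, builds the C1–O–C13 ester tether with retention at C13.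

Step 16
Reactants: 31 (2R,3R)-3-methylpent-4-en-2-yl (2R,3S,4R,5S,6S,8R)-3,5-(isopropylidenedioxy)-2,4,6,8-tetramethyl-9-oxoundecanoate
Product: 33 (2R,3R)-3-methylpent-4-en-2-yl (2R,3S,4R,5S,6S,8R,10RS)-10-bromo-3,5-(isopropylidenedioxy)-2,4,6,8-tetramethyl-9-oxoundecanoate, via silyl enol ether 32 (not isolated)
Conditions: LiHMDS, TMSCl, THF, −78 °C; then NBS, NaHCO3, THF, −78 → 0 °C
Reagents that add atoms: N-bromosuccinimide (O=C1CCC(=O)N1Br)
Why: Kinetic deprotonation with in-situ silylation occurs at the less hindered C10 methylene (not at the C8 methine or the less acidic ester C2–H) and NBS brominates the silyl enol ether at C10, whose configuration is irrelevant because the next step erases it.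

Step 17
Reactants: 33 (2R,3R)-3-methylpent-4-en-2-yl (2R,3S,4R,5S,6S,8R,10RS)-10-bromo-3,5-(isopropylidenedioxy)-2,4,6,8-tetramethyl-9-oxoundecanoate
Product: 35 (2R,3S)-3-methyl-4-oxobutan-2-yl (2R,3S,4R,5S,6S,8R,10RS)-10-bromo-3,5-(isopropylidenedioxy)-2,4,6,8-tetramethyl-9-oxoundecanoate, via vicinal diol 34 (not isolated)
Conditions: OsO4 (cat.), NaIO4, 2,6-lutidine, dioxane–H2O, rt; used crude
Reagents that add atoms: osmium tetroxide (O=[Os](=O)(=O)=O); sodium periodate ([Na+].[O-]I(=O)(=O)=O)
Why: Lemieux–Johnson cleavage (catalytic dihydroxylation, then periodate glycol cleavage) turns the vinyl group into the C11 aldehyde under buffered, non-reducing conditions that spare the α-bromo ketone and do not epimerise C12.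

Step 18
Reactants: 35 (2R,3S)-3-methyl-4-oxobutan-2-yl (2R,3S,4R,5S,6S,8R,10RS)-10-bromo-3,5-(isopropylidenedioxy)-2,4,6,8-tetramethyl-9-oxoundecanoate
Product: 37 3,5-O-isopropylidene-8,8a-deoxyoleandolide, via samarium enolate 36 (not isolated)
Conditions: SmI2 (3 equiv), THF, −78 °C, slow addition of 35 to about 2 mM final concentration; aq. NH4Cl at −78 °C
Reagents that add atoms: none
Why: Two single-electron transfers from SmI2 cleave the C10–Br bond and give the (Z)-enolate of trivalent samarium, which adds to the tethered C11 aldehyde through a chelated chair (Zimmerman–Traxler) transition state; the closest known reaction type is the SmI2-promoted intramolecular Reformatsky-type addition of α-halo ketones and esters to aldehydes used to close macrolide rings. The 14-membered ring closes in the 14-exo-trig mode at the aldehyde carbon, with both enolate carbons inside the new ring (enolendo). C10 is set by the Z geometry of the enolate in the chair, which places its methyl syn to the new C11 oxygen. C11 is set by the aldehyde face that is attacked: a (Z)-enolate avoids the syn-pentane clash between its methyl and the C12 substituents and so adds anti-Felkin (C11–O anti to the C12 methyl), and the 3,5-acetonide with the C2–C8 methyl array should restrict the chain to a fold that presents this face. The step needs chemoselectivity (C–Br reduction is far faster than ketyl formation from the aldehyde at −78 °C without additives), ring closure over oligomerisation (slow addition into excess SmI2 at high dilution) and regiochemical certainty (the enolate can form only at C10, where the bromine was). No base is present, so the β-acyloxy aldehyde should not eliminate and C8 and C12 should not epimerise.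

Step 19
Reactants: 37 3,5-O-isopropylidene-8,8a-deoxyoleandolide
Product: 38 8,8a-deoxyoleandolide
Conditions: 1 M aq. HCl, THF, 0 °C → rt
Reagents that add atoms: none
Why: Acid-catalysed hydrolysis of the acetonide (ketal cleavage) releases the 3,5-diol, while lactone and β-hydroxy ketone should tolerate dilute acid at or below room temperature.

**Compound list**

1 | cis-but-2-ene | C/C=C\C | starting material
2 | acetaldehyde | CC=O | starting material
3 | (Z)-but-2-enylpotassium | C/C=C\C[K] | intermediate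
4 | potassium (Z)-but-2-enyl(methoxy)diisopinocampheylborate | C/C=C\C[B-](OC)([C@@H]1C[C@@H]2C[C@H]([C@H]1C)C2(C)C)[C@@H]1C[C@@H]2C[C@H]([C@H]1C)C2(C)C.[K+] | intermediate
5 | (Z)-crotyldiisopinocampheylborane (isopinocampheyl groups from (+)-α-pinene) | C/C=C\CB([C@@H]1C[C@@H]2C[C@H]([C@H]1C)C2(C)C)[C@@H]1C[C@@H]2C[C@H]([C@H]1C)C2(C)C | intermediate
6 | diisopinocampheylborinic ester of 7 | C=C[C@@H](C)[C@@H](C)OB([C@@H]1C[C@@H]2C[C@H]([C@H]1C)C2(C)C)[C@@H]1C[C@@H]2C[C@H]([C@H]1C)C2(C)C | intermediate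
7 | (2R,3R)-3-methylpent-4-en-2-ol (C11–C13 unit) | C=C[C@@H](C)[C@@H](C)O | intermediate
8 | (4R)-4-benzyl-3-propanoyl-1,3-oxazolidin-2-one | CCC(=O)N1[C@H](Cc2ccccc2)COC1=O | starting material
9 | propanal | CCC=O | starting material
10 | (Z)-dibutylboron enolate of 8 | C/C=C(\OB(CCCC)CCCC)N1[C@H](Cc2ccccc2)COC1=O | intermediate
11 | dibutylboron aldolate of 12 | CC[C@H](OB(CCCC)CCCC)[C@@H](C)C(=O)N1[C@H](Cc2ccccc2)COC1=O | intermediate
12 | (4R)-4-benzyl-3-[(2R,3S)-3-hydroxy-2-methylpentanoyl]-1,3-oxazolidin-2-one | CC[C@H](O)[C@@H](C)C(=O)N1[C@H](Cc2ccccc2)COC1=O | intermediate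
13 | (4R)-4-benzyl-3-[(2R)-2-methyl-3-oxopentanoyl]-1,3-oxazolidin-2-one | CCC(=O)[C@@H](C)C(=O)N1[C@H](Cc2ccccc2)COC1=O | intermediate
14 | meso-2,4-dimethylglutaric anhydride ((3R,5S)-3,5-dimethyloxane-2,6-dione) | O=C1[C@@H](C)C[C@@H](C)C(=O)O1 | starting material
15 | meso-(2R,4S)-2,4-dimethylpentane-1,5-diol | OC[C@@H](C)C[C@@H](C)CO | intermediate
16 | (2S,4R)-5-hydroxy-2,4-dimethylpentyl acetate | CC(=O)OC[C@@H](C)C[C@@H](C)CO | intermediate
17 | (2S,4R)-2,4-dimethyl-5-oxopentyl acetate | CC(=O)OC[C@@H](C)C[C@@H](C)C=O | intermediate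
18 | (2R,4S)-5-acetoxy-2,4-dimethylpentanoic acid | CC(=O)OC[C@@H](C)C[C@@H](C)C(=O)O | intermediate
19 | (2S,4R)-5-(imidazol-1-yl)-2,4-dimethyl-5-oxopentyl acetate | CC(=O)OC[C@@H](C)C[C@@H](C)C(=O)n1ccnc1 | intermediate
20 | (2S,4R)-5-[methoxy(methyl)amino]-2,4-dimethyl-5-oxopentyl acetate | CC(=O)OC[C@@H](C)C[C@@H](C)C(=O)N(C)OC | intermediate
21 | (2R,4S)-5-hydroxy-N-methoxy-N,2,4-trimethylpentanamide | OC[C@@H](C)C[C@@H](C)C(=O)N(C)OC | intermediate
22 | (2R,4S)-N-methoxy-N,2,4-trimethyl-5-oxopentanamide (C5–C9 unit) | O=C[C@@H](C)C[C@@H](C)C(=O)N(C)OC | intermediate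
23 | (Z)-trichlorotitanium enolate of 13 | C/C=C(\O[Ti](Cl)(Cl)Cl)[C@@H](C)C(=O)N1[C@H](Cc2ccccc2)COC1=O | intermediate
24 | (4R)-4-benzyl-3-[(2R,4R,5S,6S,8R)-5-hydroxy-9-[methoxy(methyl)amino]-2,4,6,8-tetramethyl-3,9-dioxononanoyl]-1,3-oxazolidin-2-one | O=C(N1[C@H](Cc2ccccc2)COC1=O)[C@H](C)C(=O)[C@H](C)[C@@H](O)[C@@H](C)C[C@@H](C)C(=O)N(C)OC | intermediate
25 | (4R)-4-benzyl-3-[(2R,3S,4R,5S,6S,8R)-3,5-dihydroxy-9-[methoxy(methyl)amino]-2,4,6,8-tetramethyl-9-oxononanoyl]-1,3-oxazolidin-2-one | O=C(N1[C@H](Cc2ccccc2)COC1=O)[C@H](C)[C@@H](O)[C@H](C)[C@@H](O)[C@@H](C)C[C@@H](C)C(=O)N(C)OC | intermediate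
26 | 3,5-acetonide of 25 | O=C(N1[C@H](Cc2ccccc2)COC1=O)[C@H](C)[C@@H](OC3(C)C)[C@H](C)[C@@H](O3)[C@@H](C)C[C@@H](C)C(=O)N(C)OC | intermediate
27 | peroxy acid corresponding to 28 | OOC(=O)[C@H](C)[C@@H](OC1(C)C)[C@H](C)[C@@H](O1)[C@@H](C)C[C@@H](C)C(=O)N(C)OC | intermediate
28 | (2R,3S,4R,5S,6S,8R)-3,5-(isopropylidenedioxy)-9-[methoxy(methyl)amino]-2,4,6,8-tetramethyl-9-oxononanoic acid | OC(=O)[C@H](C)[C@@H](OC1(C)C)[C@H](C)[C@@H](O1)[C@@H](C)C[C@@H](C)C(=O)N(C)OC | intermediate
29 | (2R,3S,4R,5S,6S,8R)-3,5-(isopropylidenedioxy)-2,4,6,8-tetramethyl-9-oxoundecanoic acid | OC(=O)[C@H](C)[C@@H](OC1(C)C)[C@H](C)[C@@H](O1)[C@@H](C)C[C@@H](C)C(=O)CC | intermediate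
30 | mixed anhydride of 29 with 2,4,6-trichlorobenzoic acid | Clc1cc(Cl)cc(Cl)c1C(=O)OC(=O)[C@H](C)[C@@H](OC2(C)C)[C@H](C)[C@@H](O2)[C@@H](C)C[C@@H](C)C(=O)CC | intermediate
31 | (2R,3R)-3-methylpent-4-en-2-yl (2R,3S,4R,5S,6S,8R)-3,5-(isopropylidenedioxy)-2,4,6,8-tetramethyl-9-oxoundecanoate | C=C[C@@H](C)[C@@H](C)OC(=O)[C@H](C)[C@@H](OC1(C)C)[C@H](C)[C@@H](O1)[C@@H](C)C[C@@H](C)C(=O)CC | intermediate
32 | C9–C10 trimethylsilyl enol ether of 31 (E/Z mixture) | C=C[C@@H](C)[C@@H](C)OC(=O)[C@H](C)[C@@H](OC1(C)C)[C@H](C)[C@@H](O1)[C@@H](C)C[C@@H](C)C(O[Si](C)(C)C)=CC | intermediate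
33 | 10-bromo derivative of 31 (C10 epimers) | C=C[C@@H](C)[C@@H](C)OC(=O)[C@H](C)[C@@H](OC1(C)C)[C@H](C)[C@@H](O1)[C@@H](C)C[C@@H](C)C(=O)C(C)Br | intermediate
34 | vicinal diol from dihydroxylation of the vinyl group of 33 (epimers at the new carbinol and at C10) | OCC(O)[C@@H](C)[C@@H](C)OC(=O)[C@H](C)[C@@H](OC1(C)C)[C@H](C)[C@@H](O1)[C@@H](C)C[C@@H](C)C(=O)C(C)Br | intermediate
35 | (2R,3S)-3-methyl-4-oxobutan-2-yl (2R,3S,4R,5S,6S,8R,10RS)-10-bromo-3,5-(isopropylidenedioxy)-2,4,6,8-tetramethyl-9-oxoundecanoate | O=C[C@@H](C)[C@@H](C)OC(=O)[C@H](C)[C@@H](OC1(C)C)[C@H](C)[C@@H](O1)[C@@H](C)C[C@@H](C)C(=O)C(C)Br | intermediate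
36 | (Z)-diiodosamarium C9–C10 enolate of the debrominated aldehyde ester | O=C[C@@H](C)[C@@H](C)OC(=O)[C@H](C)[C@@H](OC1(C)C)[C@H](C)[C@@H](O1)[C@@H](C)C[C@@H](C)/C(O[Sm](I)I)=C/C | intermediate
37 | 3,5-O-isopropylidene-8,8a-deoxyoleandolide | O=C1[C@H](C)[C@@H](OC2(C)C)[C@H](C)[C@@H](O2)[C@@H](C)C[C@@H](C)C(=O)[C@H](C)[C@@H](O)[C@@H](C)[C@@H](C)O1 | intermediate
38 | 8,8a-deoxyoleandolide | C[C@@H]1[C@@H](O)[C@@H](C)C[C@@H](C)C(=O)[C@H](C)[C@@H](O)[C@@H](C)[C@@H](C)OC(=O)[C@H](C)[C@H]1O | target

**Step count and risks**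

Total step count: 19. Longest linear sequence: 16 steps (steps 4–19, from anhydride 14).

Steps most likely to fail:

1. Step 18 (key step). What may go wrong: intermolecular aldol addition or protonation of the samarium enolate outrunning ring closure, attack on the wrong aldehyde face under the conformational bias of the forming ring, or acyl migration from O13 to the new O11 alkoxide. Fallback (ring closure moved from C10–C11 to the lactone bond C1–O13; sets out from keto acid 29 and alcohol 7, comes back at 37): 7 is converted with 4-methoxybenzyl trichloroacetimidate and catalytic TfOH into its 4-methoxybenzyl ether F1, whose vinyl group is cleaved (OsO4 cat., NaIO4, 2,6-lutidine) to (2S,3R)-3-[(4-methoxybenzyl)oxy]-2-methylbutanal F2. Keto acid 29 is taken with LiHMDS (2.2 equiv, THF, −78 °C) to its carboxylate (Z)-enolate and added to F2 in an intermolecular syn-aldol reaction to give the 11-hydroxy seco acid F3. Silylation of O11 (TBSOTf, 2,6-lutidine; then K2CO3 in MeOH to free the acid) gives the 11-O-silyl acid F4. DDQ in wet CH2Cl2 removes the 4-methoxybenzyl group to give the 13-hydroxy acid F5. Yamaguchi macrolactonisation (2,4,6-trichlorobenzoyl chloride, Et3N; then DMAP in toluene at high dilution) closes the ring as the 11-O-silyl macrolide F6, and HF·pyridine in MeCN removes the silyl ether to deliver 37.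

2. Step 16. What may go wrong: deprotonation on the C8 side of the ketone or at C2 of the ester (with loss of configuration or elimination of O3), and double bromination. Fallback (position of the enol ether fixed by a vinyl group instead of by kinetic deprotonation; sets out from Weinreb acid 28 and alcohol 7, comes back at 33): Yamaguchi esterification of 28 with 7 gives the Weinreb amide ester F7. Vinylmagnesium bromide (THF, −20 °C, acidic quench) gives the vinyl ketone F8. Conjugate hydrosilylation with PhMe2SiH and catalytic [(Ph3P)CuH]6 in toluene gives only the C9–C10 dimethylphenylsilyl enol ether F9, since the terminal alkene and the ester do not react with the copper hydride. NBS at −78 °C then gives 33.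

3. Step 15. What may go wrong: slow acylation of the hindered secondary alcohol, which leaves the activated acid time to epimerise at C2 through a ketene or to lose the C3 oxygen by elimination. Fallback (the alcohol is activated instead of the acid; sets out from keto acid 29 and acetaldehyde 2, comes back at 31): (E)-crotylboration of 2 (trans-but-2-ene, KOtBu, n-BuLi, (+)-Ipc2BOMe, BF3·OEt2; then NaOH, H2O2) gives the C13-epimeric alcohol (2S,3R)-3-methylpent-4-en-2-ol F10. A Mitsunobu reaction of F10 with 29 (PPh3, DIAD, toluene, 0 °C → rt) forms the C1–O13 bond with inversion at C13 and so gives ester 31 without an activated acyl species that could epimerise C2.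

**Further compounds**

F1 | step 18 | 1-methoxy-4-({[(2R,3R)-3-methylpent-4-en-2-yl]oxy}methyl)benzene | C=C[C@@H](C)[C@@H](C)OCc1ccc(OC)cc1
F2 | step 18 | (2S,3R)-3-[(4-methoxybenzyl)oxy]-2-methylbutanal | O=C[C@@H](C)[C@@H](C)OCc1ccc(OC)cc1
F3 | step 18 | 11-hydroxy-3,5-(isopropylidenedioxy)-13-[(4-methoxybenzyl)oxy]-2,4,6,8,10,12-hexamethyl-9-oxotetradecanoic acid (stereocentres as in 38) | OC(=O)[C@H](C)[C@@H](OC1(C)C)[C@H](C)[C@@H](O1)[C@@H](C)C[C@@H](C)C(=O)[C@H](C)[C@@H](O)[C@@H](C)[C@@H](C)OCc2ccc(OC)cc2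
F4 | step 18 | 11-[(tert-butyldimethylsilyl)oxy]-3,5-(isopropylidenedioxy)-13-[(4-methoxybenzyl)oxy]-2,4,6,8,10,12-hexamethyl-9-oxotetradecanoic acid (stereocentres as in 38) | OC(=O)[C@H](C)[C@@H](OC1(C)C)[C@H](C)[C@@H](O1)[C@@H](C)C[C@@H](C)C(=O)[C@H](C)[C@@H](O[Si](C)(C)C(C)(C)C)[C@@H](C)[C@@H](C)OCc2ccc(OC)cc2
F5 | step 18 | 11-[(tert-butyldimethylsilyl)oxy]-13-hydroxy-3,5-(isopropylidenedioxy)-2,4,6,8,10,12-hexamethyl-9-oxotetradecanoic acid (stereocentres as in 38) | OC(=O)[C@H](C)[C@@H](OC1(C)C)[C@H](C)[C@@H](O1)[C@@H](C)C[C@@H](C)C(=O)[C@H](C)[C@@H](O[Si](C)(C)C(C)(C)C)[C@@H](C)[C@@H](C)O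
F6 | step 18 | 11-O-(tert-butyldimethylsilyl)-3,5-O-isopropylidene-8,8a-deoxyoleandolide | O=C1[C@H](C)[C@@H](OC2(C)C)[C@H](C)[C@@H](O2)[C@@H](C)C[C@@H](C)C(=O)[C@H](C)[C@@H](O[Si](C)(C)C(C)(C)C)[C@@H](C)[C@@H](C)O1
F7 | step 16 | (2R,3R)-3-methylpent-4-en-2-yl (2R,3S,4R,5S,6S,8R)-3,5-(isopropylidenedioxy)-9-[methoxy(methyl)amino]-2,4,6,8-tetramethyl-9-oxononanoate | C=C[C@@H](C)[C@@H](C)OC(=O)[C@H](C)[C@@H](OC1(C)C)[C@H](C)[C@@H](O1)[C@@H](C)C[C@@H](C)C(=O)N(C)OC
F8 | step 16 | (2R,3R)-3-methylpent-4-en-2-yl (2R,3S,4R,5S,6S,8R)-3,5-(isopropylidenedioxy)-2,4,6,8-tetramethyl-9-oxoundec-10-enoate | C=C[C@@H](C)[C@@H](C)OC(=O)[C@H](C)[C@@H](OC1(C)C)[C@H](C)[C@@H](O1)[C@@H](C)C[C@@H](C)C(=O)C=C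
F9 | step 16 | (Z)-C9–C10 dimethylphenylsilyl enol ether of 31 | C=C[C@@H](C)[C@@H](C)OC(=O)[C@H](C)[C@@H](OC1(C)C)[C@H](C)[C@@H](O1)[C@@H](C)C[C@@H](C)/C(O[Si](C)(C)c2ccccc2)=C/C
F10 | step 15 | (2S,3R)-3-methylpent-4-en-2-ol | C=C[C@@H](C)[C@H](C)O
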